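## Retrosynthetic overview
1. Target 16 ⇒ acylation of the C8-OH of diol 13 with a masked 4-hydroxybenzoyl unit (14).
2. 13 ⇒ reagent-controlled reduction of the C8 ketone (12), which comes from reductive C9–O cleavage of epoxy dienone 11.
3. 11 ⇒ the only carbocycle-forming step, closing C6=C7 (farnesyl C1→C10) by intramolecular olefination of the linear C15 farnesane chain 10.
4. 10 ⇒ epoxy dialdehyde 6 plus diethyl isobutylphosphonate 7 (supplies C7 and iPr).
5. 6 ⇒ Sharpless mono-epoxidation of symmetric diol 4 ⇐ hepta-1,6-diyne 1. Ring order: oxirane first (temporary), then the ten-membered ring.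

Assumption: the presumed biosynthesis is FPP → 1,10-closure (germacrane C6–C7) → germacrene-C-type 4,6-diene → 8-oxygenation/acylation and hydration at C10; germacrane numbering is used (C4 vinyl-Me carbon, C7 iPr carbon, C8 ester carbinol, C10 tertiary carbinol), so the target is (4E,6Z,8S,10S).

## Route

Step 1
Reactants: 1 hepta-1,6-diyne
Product: 4 (2E,7E)-3,7-dimethylnona-2,7-diene-1,9-diol, via bis-alkenylalane 2 (not isolated), via dilithium bis-alanate 3 (not isolated)
Conditions: Me3Al (6 equiv), Cp2ZrCl2 (0.5 equiv), CH2Cl2, 0 °C→rt; strip volatiles; n-BuLi (2.1 equiv), hexane–THF, −30 °C; (CH2O)n, rt; 1 M HCl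
Reagents that add atoms: trimethylaluminium C[Al](C)C; paraformaldehyde (reacts as formaldehyde) C=O
Why: Double Negishi Zr-catalysed syn-carboalumination puts Me on the internal and Al on the terminal carbon of each alkyne, so both trisubstituted alkenes are E, and the alanate is hydroxymethylated with retention.

Step 2
Reactants: 4 (2E,7E)-3,7-dimethylnona-2,7-diene-1,9-diol
Product: 5 [(2S,3S)-3-[(4E)-6-hydroxy-4-methylhex-4-en-1-yl]-3-methyloxiran-2-yl]methanol
Conditions: Ti(OiPr)4 (10 mol %), L-(+)-DIPT (13 mol %), t-BuOOH (0.9 equiv), 4 Å MS, CH2Cl2, −25 °C; recycle recovered 4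
Reagents that add atoms: tert-butyl hydroperoxide CC(C)(C)OO
Why: In this Katsuki–Sharpless asymmetric epoxidation the two allylic alcohol ends are equivalent, so reaction at either gives the same product, and L-(+)-tartrate gives the (2S,3S)-oxirane as with geraniol (about 95 % ee), which fixes the C10–O bond in the (10S) sense of the target.

Step 3
Reactants: 5 epoxy diol
Product: 6 (2R,3S)-3-methyl-3-[(4E)-4-methyl-6-oxohex-4-en-1-yl]oxirane-2-carbaldehyde
Conditions: TEMPO (10 mol %), PhI(OAc)2 (2.3 equiv), CH2Cl2, rt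
Reagents that add atoms: none
Why: Oxoammonium (TEMPO/BAIB) oxidation takes both primary alcohols to aldehydes under near-neutral conditions that leave the oxirane and the E-enal intact (C9 changes from S to R by CIP priority only).

Step 4
Reactants: 6 epoxy dialdehyde; 7 diethyl (2-methylpropyl)phosphonate
Product: 9 diethyl {1-hydroxy-3-methyl-1-[(2S,3S)-3-methyl-3-[(4E)-4-methyl-6-oxohex-4-en-1-yl]oxiran-2-yl]butan-2-yl}phosphonate (C7/C8 epimer mixture), via lithiated phosphonate 8 (not isolated)
Conditions: 7, n-BuLi (1.0 equiv), THF, −78 °C; cannulate slowly into 6 (1.0 equiv), THF, −90 °C; AcOH quench at −78 °C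
Reagents that add atoms: none
Why: In this 1,2-addition of a phosphonate carbanion the non-conjugated, α-oxygenated oxirane carbaldehyde is far more electrophilic than the β,β-disubstituted enal, and the new C7/C8 centres do not matter because both become sp2 later.

Step 5
Reactants: 9 β-hydroxyphosphonate
Product: 10 diethyl {3-methyl-1-[(2R,3S)-3-methyl-3-[(4E)-4-methyl-6-oxohex-4-en-1-yl]oxiran-2-yl]-1-oxobutan-2-yl}phosphonate (C7 epimers)
Conditions: Dess–Martin periodinane (1.3 equiv), CH2Cl2, 0 °C→rt
Reagents that add atoms: none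
Why: Dess–Martin oxidation of the only remaining alcohol gives the β-ketophosphonate without touching enal, oxirane or alkene, and completes the linear farnesane chain (farnesyl C1 aldehyde, C10 carbanion precursor).

Step 6 (key step)
Reactants: 10 keto phosphonate enal
Product: 11 (4E,6Z,9R,10S)-9,10-epoxygermacra-4,6-dien-8-one
Conditions: LiCl (10 equiv), DBU (3 equiv), MeCN, 25–40 °C; 10 added by syringe pump over 20 h (final 0.5 mM)
Reagents that add atoms: none
Why: In this intramolecular Horner–Wadsworth–Emmons olefination (Masamune–Roush) the Li-chelated C7 carbanion attacks the C6 aldehyde, which is the 1,10-closure with the natural polarity, and phosphate loss stands in for the final deprotonation to the germacrene-C diene; the E-alkene and trans-oxirane pre-fold the chain, and both the ring (only a ring-cis alkene fits next to 4E) and the bulky iPr (prefers to lie trans to C5) favour 6Z.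

Step 7
Reactants: 11 epoxy dienone
Product: 12 (4E,6Z,10S)-10-hydroxygermacra-4,6-dien-8-one
Conditions: SmI2 (2.5 equiv), THF–MeOH, −90 °C, 10 min; pH 7 buffer
Reagents that add atoms: none
Why: Molander-type single-electron reduction of an α,β-epoxy ketone cleaves only the Cα–O (C9–O) bond faster than the dienone is reduced, so the C10–O bond and its configuration are untouched, and the cold buffered quench avoids retro-aldol.

Step 8
Reactants: 12 β-hydroxy dienone
Product: 13 (4E,6Z,8S,10S)-germacra-4,6-diene-8,10-diol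
Conditions: (R)-Me-CBS (0.2 equiv), catecholborane (2.5 equiv), toluene, −78 °C; MeOH, then aq. NaHCO3
Reagents that add atoms: none
Why: In this Corey–Bakshi–Shibata 1,2-reduction the α-isopropyl-dienyl side acts as the large group and C9H2 as the small one, so the (R)-catalyst gives (8S), which is syn to 10-OH; any minor (10R) material becomes the separable anti diastereomer, which raises the ee of 13.

Step 9
Reactants: 13 diol; 14 4-acetoxybenzoyl chloride
Product: 16 (1S,2Z,4E,9S)-9-hydroxy-5,9-dimethyl-2-(propan-2-yl)cyclodeca-2,4-dien-1-yl 4-hydroxybenzoate (target), via phenol acetate 15 (not isolated)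
Conditions: 14 (1.3 equiv), Et3N, DMAP (0.2 equiv), CH2Cl2, 0 °C→rt; then pyrrolidine (5 equiv), rt, 30 min
Reagents that add atoms: none
Why: DMAP-catalysed acylation reaches only the secondary C8-OH because the tertiary C10-OH is inert, and pyrrolidine aminolysis removes the activated aryl acetate much faster than the alkyl benzoate; no stereocentre is touched.

## Compound list
1 | hepta-1,6-diyne | C#CCCCC#C | starting material
2 | (1E,6E)-1,7-bis(dimethylalumanyl)-2,6-dimethylhepta-1,6-diene | C[Al](C)/C=C(\C)CCC/C(C)=C/[Al](C)C | intermediate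
3 | dilithium bis(butyl-dimethyl-alkenyl)alanate of 2 | [Li+].[Li+].CCCC[Al-](C)(C)/C=C(\C)CCC/C(C)=C/[Al-](C)(C)CCCC | intermediate
4 | (2E,7E)-3,7-dimethylnona-2,7-diene-1,9-diol | OC/C=C(\C)CCC/C(C)=C/CO | intermediate
5 | [(2S,3S)-3-[(4E)-6-hydroxy-4-methylhex-4-en-1-yl]-3-methyloxiran-2-yl]methanol | OC[C@@H]1O[C@@]1(C)CCC/C(C)=C/CO | intermediate
6 | (2R,3S)-3-methyl-3-[(4E)-4-methyl-6-oxohex-4-en-1-yl]oxirane-2-carbaldehyde | O=C[C@@H]1O[C@@]1(C)CCC/C(C)=C/C=O | intermediate
7 | diethyl (2-methylpropyl)phosphonate | CCOP(=O)(CC(C)C)OCC | starting material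
8 | diethyl (1-lithio-2-methylpropyl)phosphonate | [Li]C(C(C)C)P(=O)(OCC)OCC | intermediate
9 | β-hydroxyphosphonate (C7/C8 epimers, oxirane 2S,3S) | CCOP(=O)(OCC)C(C(C)C)C(O)[C@@H]1O[C@@]1(C)CCC/C(C)=C/C=O | intermediate
10 | β-ketophosphonate enal (C7 epimers, oxirane 2R,3S) | CCOP(=O)(OCC)C(C(C)C)C(=O)[C@@H]1O[C@@]1(C)CCC/C(C)=C/C=O | intermediate
11 | (4E,6Z,9R,10S)-9,10-epoxygermacra-4,6-dien-8-one | C/C1=C\C=C(\C(C)C)C(=O)[C@@H]2O[C@@]2(C)CCC1 | intermediate
12 | (4E,6Z,10S)-10-hydroxygermacra-4,6-dien-8-one | C/C1=C\C=C(\C(C)C)C(=O)C[C@@](C)(O)CCC1 | intermediate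
13 | (4E,6Z,8S,10S)-germacra-4,6-diene-8,10-diol | C/C1=C\C=C(\C(C)C)[C@@H](O)C[C@@](C)(O)CCC1 | intermediate
14 | 4-acetoxybenzoyl chloride | CC(=O)Oc1ccc(cc1)C(Cl)=O | starting material
15 | 8-O-(4-acetoxybenzoyl) derivative of 13 | C/C1=C\C=C(\C(C)C)[C@@H](OC(=O)c2ccc(OC(C)=O)cc2)C[C@@](C)(O)CCC1 | intermediate
16 | (4E,6Z,8S,10S)-8-(4-hydroxybenzoyloxy)germacra-4,6-dien-10-ol | C/C1=C\C=C(\C(C)C)[C@@H](OC(=O)c2ccc(O)cc2)C[C@@](C)(O)CCC1 | target

## Totals and risks
Total steps: 9. Longest linear sequence: 9 (1 → 16).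

**Step 6 (ten-membered HWE with an α-branched phosphonate).** The fallback sets out from 6 and returns at 11. It keeps the C6–C7 closure but replaces the olefination with a macro-aldolisation followed by dehydration.
- Isobutylmagnesium bromide (1.0 equiv, THF, −78 °C) adds to the oxirane carbaldehyde of 6 to give the epoxy alcohol F1.
- Dess–Martin oxidation gives the epoxy isobutyl ketone F2. It can enolise only towards C7, because C9 is an oxirane C–H.
- KHMDS (THF, −78 °C, 1 mM) closes the ring to the macrocyclic aldol F3.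
- MsCl/Et3N gives the mesylate F4, and DBU eliminates it to 11.

**Step 7 (SET opening next to a reducible dienone, with a retro-aldol-prone product).** The fallback sets out from 11 and returns at 13, bypassing 12. It swaps the order of events and uses an SN2 hydride opening instead of electron transfer.
- (R)-Me-CBS/catecholborane first reduces the ketone to the epoxy dienol F5. This is 8R by CIP but has the same spatial sense as 8S in 13.
- LiEt3BH (THF, 0 °C) then attacks C9, the only non-quaternary oxirane carbon, and gives 13.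

**Step 8 (the macrocycle's facial bias may override the catalyst).** The fallback sets out from 12 and returns at 15. It exploits the substrate bias and then inverts C8.
- NaBH4/CeCl3 (or (S)-Me-CBS) gives the 8-epimeric diol F6.
- Mitsunobu esterification with 4-acetoxybenzoic acid (PPh3, DIAD, toluene, 0 °C) inverts C8 while installing the ester, giving 15.
- 15 is deacetylated with pyrrolidine as in step 9.

## Further compounds
F1 | step 6 | (2E)-6-[(2S,3S)-3-(1-hydroxy-3-methylbutyl)-2-methyloxiran-2-yl]-3-methylhex-2-enal | CC(C)CC(O)[C@@H]1O[C@@]1(C)CCC/C(C)=C/C=O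
F2 | step 6 | (2E)-3-methyl-6-[(2S,3R)-2-methyl-3-(3-methylbutanoyl)oxiran-2-yl]hex-2-enal | CC(C)CC(=O)[C@@H]1O[C@@]1(C)CCC/C(C)=C/C=O
F3 | step 6 | (4E,9R,10S)-9,10-epoxy-6-hydroxygermacr-4-en-8-one (C6/C7 epimers) | C/C1=C\C(O)C(C(C)C)C(=O)[C@@H]2O[C@@]2(C)CCC1
F4 | step 6 | 6-O-methanesulfonate of F3 | C/C1=C\C(OS(C)(=O)=O)C(C(C)C)C(=O)[C@@H]2O[C@@]2(C)CCC1
F5 | step 7 | (4E,6Z,8R,9S,10S)-9,10-epoxygermacra-4,6-dien-8-ol | C/C1=C\C=C(\C(C)C)[C@@H](O)[C@@H]2O[C@@]2(C)CCC1
F6 | step 8 | (4E,6Z,8R,10S)-germacra-4,6-diene-8,10-diol | C/C1=C\C=C(\C(C)C)[C@H](O)C[C@@](C)(O)CCC1
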